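In a one-step world, each point of substrate lost would be a point of product. Cedar, a racemate under held gas, may not be that world: its substrates may also pass through the achiral form towards waste.

| flask | left-handed substrate | right-handed substrate | gas | remark | time |
|---|---|---|---|---|---|
| cedar | 0.80 M | 0.80 M | 48 mM (held) | the very flask that is asked about, followed so far |  |
| maple | 1.6 M | 1.6 M | 48 mM (held) | run made earlier |  |
| flask | 0.80 M | 0.80 M | 48 mM (held) |  | 40 h |

| run | time / h | left-handed product / % | right-handed product / % | left-handed substrate / % |
|---|---|---|---|---|
| cedar | 0.833 | 3.7 | 0.9 | 41.2 |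
| cedar | 2.50 | 5.4 | 4.1 | 33.5 |
| cedar | 5.00 | 11.1 | 4.1 | 25.1 |
| cedar | 6.00 | 13.6 | 5.8 | 21.3 |
| cedar | 10.0 | 16.5 | 9.3 | 14.3 |
| cedar | 12.0 | 18.1 | 12.2 | 14.9 |
| cedar | 15.0 | 21.2 | 12.6 | 11.8 |
| maple | 0.833 | 1.6 | 2.4 | 43.9 |
| maple | 2.50 | 3.3 | 2.7 | 31.7 |
| maple | 5.00 | 10.4 | 5.1 | 25.8 |
| maple | 6.00 | 11.4 | 7.2 | 22.1 |
| maple | 10.0 | 15.8 | 9.5 | 19.7 |
| maple | 12.0 | 18.5 | 10.2 | 14.1 |
| maple | 15.0 | 20.1 | 12.6 | 11.6 |

(each reading ± 1 percentage point)

- partner is single-handed; left-handed substrate and right-handed substrate are mirror images of each other, charged as a racemate, each of them at the stated concentration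
- at the start none of partner is dissolved
- what may be going on: partner + left-handed substrate -> left-handed product; partner + right-handed substrate -> right-handed product; left-handed substrate <-> achiral form; right-handed substrate <-> achiral form; achiral form -> waste; partner <-> dormant form; gas <-> partner; partner -> decomposed reagent
- an excess is the difference of the two amounts in percent of their sum
- an excess is below zero if the other one leads
- the handed part of partner does not stay in what it makes, so the products of the two hands are mirror images too

- left-handed product and right-handed product together, in percent of the left-handed substrate and right-handed substrate charged together, at 40 h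
- excess of left-handed product over right-handed product in the product at 40 h
- whether the exchange between left-handed substrate and right-handed substrate keeps pace with the reaction: how far the product's excess at 40 h gets from its value without exchange to its value with instant exchange (above 80% keeps pace, below 20% hardly takes part, else lags behind)

From 5.00 h to 15.0 h, cedar gains 19 percentage points of product. Over the same window its two substrates lose 27 points, the unread right-handed substrate being counted equal to the left-handed. The harvest is therefore 0.699: product gained per point of the two substrates lost over a window. Maple, at 1.6 M, reads 0.606 over the same window, and the estimate keeps cedar's value. At 15.0 h, cedar still holds 23.6% of substrate. If that goes at the same harvest, the yield at 40 h is about 50.3%.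

The forecast, by a different route, gives 51% (43% to 60%) and an excess of 19% (13% to 25%). It calls the result “intermediate between the limits”, so the exchange lags behind.

Cedar gives 48.6% and an excess of 23.3%; the exchange lags behind, at 71% of the way.

    partner + left-handed substrate → left-handed product (k = 1.51 L mol⁻¹ h⁻¹)
    partner + right-handed substrate → right-handed product (k = 0.835 L mol⁻¹ h⁻¹)
    left-handed substrate ⇌ achiral form (K = 1.04, k = 0.189 h⁻¹)
    right-handed substrate ⇌ achiral form (K = 1.04, k = 0.189 h⁻¹)
    achiral form → waste (k = 0.114 h⁻¹)
    partner ⇌ dormant form (K = 21.1, k = 0.294 h⁻¹)
    gas ⇌ partner, rate k7*(csat - [partner]) (kL = 8.79 h⁻¹)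
    partner → decomposed reagent (k = 0.200 h⁻¹)

At 40.0 h, cedar holds 45.1% of waste. Between 20.0 h and 40.0 h, its two substrates fall by 14 points. The harvest of 0.699 turns that fall into 9.5 points of product, and cedar's product rises by 9.7 points.

The readings stem from a simulated flask for substances that don't exist; the scatter is artificial.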